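**Plan**

Numbering of the target is that of 1-benzoxepine (O1, C2–C5, C5a, C6–C9, C9a).

1. Retrosynthesis cuts, in this order: C3=C4 (ring-closing metathesis), C4–C5 (Negishi vinylation), C2–C3 (substitution at an acetal carbon), C7–Br (Appel), the ring bond C6–C7 (radical–carbonyl closure), and C5a–C6 (epoxide opening).
2. Enabling feature: in the cyclohexane ring the gem-dimethyl carbon C6 lies between the ring-fusion CH C5a and the bromomethine C7. An isopropenyl group on C5a is therefore a masked tertiary C6 radical, and C7, reached through C5a–C9a–C9–C8, can be an aldehyde carbon.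
3. Forward order: geraniol → epoxy alcohol → isopropenyl diol → bromomethyl-1,3-dioxane (a temporary ring that later supplies C1, its bromine and C2) → aldehyde → cyclohexane ring (step 5) → C7 bromide → dioxane opened to the tertiary ether → oxepene ring last.
4. Stereochemistry: C9a from the Sharpless epoxidation; C5a by SN2 inversion of that epoxide; C7 by equatorial hydride delivery followed by SN2 inversion; C2 by invertive substitution at the acetal carbon, whose configuration the chair dioxane fixes.

Key step: step 5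

Remark: the C6 epimer ratio of alcohol 9 is left open on purpose, because both epimers converge at ketone 10.

**Step 1**
Reactants: 1 geraniol
Product: 2 [(2S,3S)-3-methyl-3-(4-methylpent-3-en-1-yl)oxiran-2-yl]methanol
Conditions: Ti(OiPr)4 (5 mol%), L-(+)-diethyl tartrate (7 mol%), t-BuOOH, 4 Å MS, CH2Cl2, −20 °C
Reagents that add atoms: tert-butyl hydroperoxide, CC(C)(C)OO
Why: Katsuki–Sharpless asymmetric epoxidation of the allylic alcohol, in which the titanium L-(+)-tartrate complex delivers oxygen to the face that gives the 2S,3S epoxide and so fixes the later C9a.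

**Step 2**
Reactants: 2 [(2S,3S)-3-methyl-3-(4-methylpent-3-en-1-yl)oxiran-2-yl]methanol; 3 isopropenylmagnesium bromide
Product: 4 (2R,3S)-3,7-dimethyl-2-(prop-1-en-2-yl)oct-6-ene-1,3-diol
Conditions: 3 (3 equiv), CuI (20 mol%), THF/Et2O, −30 → 0 °C
Reagents that add atoms: isopropenylmagnesium bromide (3), CC(=C)[Mg]Br
Why: Copper-catalysed Grignard opening of a 2,3-epoxy alcohol should occur by SN2 attack with inversion at the less substituted C2 (the tertiary C3 is shielded), and anti opening of the E-derived epoxide gives the relative configuration of the later trans ring fusion.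

**Step 3**
Reactants: 4 (2R,3S)-3,7-dimethyl-2-(prop-1-en-2-yl)oct-6-ene-1,3-diol
Product: 6 (2R,4S,5R)-2-(bromomethyl)-4-methyl-4-(4-methylpent-3-en-1-yl)-5-(prop-1-en-2-yl)-1,3-dioxane, via primary vinyl ether 5 (not isolated)
Conditions: [IrCl(cod)]2 (1 mol%), Na2CO3, vinyl acetate, toluene, 100 °C; volatiles removed; then NBS, CH2Cl2, −78 → 0 °C
Reagents that add atoms: vinyl acetate, C=COC(C)=O; N-bromosuccinimide, O=C1CCC(=O)N1Br
Why: Iridium-catalysed transfer vinylation should take only the primary hydroxyl, and bromination of the electron-rich enol ether gives a bromo-oxocarbenium ion that the tertiary hydroxyl traps through a six-membered chair (intramolecular haloacetalization), with the E oxocarbenium placing CH2Br equatorial, which is also the thermodynamic acetal epimer.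

**Step 4**
Reactants: 6 (2R,4S,5R)-2-(bromomethyl)-4-methyl-4-(4-methylpent-3-en-1-yl)-5-(prop-1-en-2-yl)-1,3-dioxane
Product: 8 3-[(2R,4S,5R)-2-(bromomethyl)-4-methyl-5-(prop-1-en-2-yl)-1,3-dioxan-4-yl]propanal, via side-chain epoxide 7 (not isolated)
Conditions: mCPBA (1.05 equiv), NaHCO3, CH2Cl2, −10 °C; then H5IO6, THF/H2O, 0 °C
Reagents that add atoms: meta-chloroperoxybenzoic acid, OOC(=O)c1cccc(Cl)c1
Why: Prilezhaev epoxidation should select the electron-rich trisubstituted alkene over the hindered 1,1-disubstituted one, and periodic acid then hydrolyses the epoxide and cleaves the glycol (Malaprade cleavage) to the aldehyde and acetone, while the bromine makes the acetal slow to ionize in acid.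

**Step 5**
Reactants: 8 3-[(2R,4S,5R)-2-(bromomethyl)-4-methyl-5-(prop-1-en-2-yl)-1,3-dioxan-4-yl]propanal
Product: 9 (2R,4aR,6S,8aS)-2-(bromomethyl)-5,5,8a-trimethylhexahydro-4H-1,3-benzodioxin-6-ol
Conditions: Fe(acac)3 (50 mol%), PhSiH3 (2.5 equiv), EtOH, 60 °C
Reagents that add atoms: none
Why: The hydridoiron species made from Fe(acac)3 and PhSiH3 gives a hydrogen atom to the CH2 end of the 1,1-disubstituted alkene (Mukaiyama-type metal-hydride hydrogen-atom transfer), so the future C6 of the target becomes a tertiary radical that carries both methyl groups. This radical adds to the aldehyde carbon, the future C7, and the alkoxy radical is reduced by divalent iron and protonated by ethanol, which returns trivalent iron; the closest known reaction type is the iron-hydride-initiated radical cyclization of alkene-tethered ketones and the related radical addition of alkenes to aldehydes. The cyclohexane closes in the 6-exo-trig mode onto C=O and is trans-fused to the dioxane because the radical-bearing arm on C5 and the formylethyl arm on C4 of the chair acetal are both equatorial, so the configurations of the future C5a and C9a are carried over unchanged. The one new stereocentre, the carbinol carbon, is set by a chair transition state with the C–O bond pseudo-equatorial and should be mainly 6S in 9, but it is removed in step 6. The step needs ring closure to outrun reduction of the tertiary radical and reopening of the alkoxy radical: an aldehyde is the fastest carbonyl acceptor for a 6-exo closure, the dioxane holds the two arms gauche, iron and ethanol trap the alkoxy radical, and the substrate has no second alkene and only an unreactive primary C–Br bond.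

**Step 6**
Reactants: 9 (2R,4aR,6S,8aS)-2-(bromomethyl)-5,5,8a-trimethylhexahydro-4H-1,3-benzodioxin-6-ol
Product: 10 (2R,4aR,8aS)-2-(bromomethyl)-5,5,8a-trimethyl-4a,7,8,8a-tetrahydro-4H-1,3-benzodioxin-6(5H)-one
Conditions: Dess–Martin periodinane, NaHCO3, CH2Cl2, rt
Reagents that add atoms: none
Why: Dess–Martin oxidation of the hindered secondary alcohol should merge any mixture of C6 epimers into one ketone, which cannot enolize towards the quaternary carbon.

**Step 7**
Reactants: 10 (2R,4aR,8aS)-2-(bromomethyl)-5,5,8a-trimethyl-4a,7,8,8a-tetrahydro-4H-1,3-benzodioxin-6(5H)-one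
Product: 11 (2R,4aR,6R,8aS)-2-(bromomethyl)-5,5,8a-trimethylhexahydro-4H-1,3-benzodioxin-6-ol
Conditions: LiBH(s-Bu)3 (L-Selectride), THF, −78 °C; then H2O
Reagents that add atoms: none
Why: The bulky trialkylborohydride should attack the cyclohexanone from the equatorial side, away from the 1,3-diaxial hydrogens, and give the axial 6R alcohol (substrate-controlled reduction).

**Step 8**
Reactants: 11 (2R,4aR,6R,8aS)-2-(bromomethyl)-5,5,8a-trimethylhexahydro-4H-1,3-benzodioxin-6-ol
Product: 12 (2R,4aR,6S,8aS)-6-bromo-2-(bromomethyl)-5,5,8a-trimethylhexahydro-4H-1,3-benzodioxine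
Conditions: CBr4, PPh3, toluene, 0 → 60 °C
Reagents that add atoms: carbon tetrabromide, BrC(Br)(Br)Br
Why: Appel reaction, in which bromide displaces the axial alkoxyphosphonium group by SN2 with inversion and so places bromine equatorial, the 7S centre of the target.

**Step 9**
Reactants: 12 (2R,4aR,6S,8aS)-6-bromo-2-(bromomethyl)-5,5,8a-trimethylhexahydro-4H-1,3-benzodioxine; 3 isopropenylmagnesium bromide
Product: 13 [(1R,3S,6S)-3-bromo-6-{[(2R)-1-bromo-3-methylbut-3-en-2-yl]oxy}-2,2,6-trimethylcyclohexyl]methanol
Conditions: 3 (2 equiv), CuI (2 equiv), Et2O, −40 °C; then BF3·OEt2 (2 equiv) and 12, −78 → −30 °C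
Reagents that add atoms: isopropenylmagnesium bromide (3), CC(=C)[Mg]Br
Why: Lewis-acid-promoted substitution of a cyclic acetal by an organocopper reagent: BF3 should bind the less hindered O3 on the primary carbon, the C2–O3 bond breaks and the alkenyl group enters anti to it, so the acetal carbon is inverted to the 2R centre of the target while the tertiary oxygen stays as the ether.

**Step 10**
Reactants: 13 [(1R,3S,6S)-3-bromo-6-{[(2R)-1-bromo-3-methylbut-3-en-2-yl]oxy}-2,2,6-trimethylcyclohexyl]methanol
Product: 14 (1S,2S,4S)-4-bromo-1-{[(2R)-1-bromo-3-methylbut-3-en-2-yl]oxy}-2-(iodomethyl)-1,3,3-trimethylcyclohexane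
Conditions: PPh3, I2, imidazole, toluene, 60 °C
Reagents that add atoms: iodine, II
Why: Appel-type iodination of the primary alcohol, since iodide is a small and strong enough nucleophile for SN2 at this β-branched carbon and no stereocentre is touched.

**Step 11**
Reactants: 14 (1S,2S,4S)-4-bromo-1-{[(2R)-1-bromo-3-methylbut-3-en-2-yl]oxy}-2-(iodomethyl)-1,3,3-trimethylcyclohexane; 15 vinyl bromide
Product: 17 (1S,2S,4S)-4-bromo-1-{[(2R)-1-bromo-3-methylbut-3-en-2-yl]oxy}-1,3,3-trimethyl-2-(prop-2-en-1-yl)cyclohexane, via alkylzinc iodide 16 (not isolated)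
Conditions: Zn dust (activated), LiCl, THF, 25 °C; then 15, Pd(PPh3)4 (5 mol%), THF, 25 → 40 °C
Reagents that add atoms: vinyl bromide (15), C=CBr
Why: Zinc should insert into the primary C–I bond at room temperature and leave both C–Br bonds, and Negishi coupling of the alkylzinc with vinyl bromide under zerovalent palladium then makes the C4–C5 bond without an SN2 step by a carbon nucleophile at the hindered carbon.

**Step 12**
Reactants: 17 (1S,2S,4S)-4-bromo-1-{[(2R)-1-bromo-3-methylbut-3-en-2-yl]oxy}-1,3,3-trimethyl-2-(prop-2-en-1-yl)cyclohexane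
Product: 18 palisadin B, (2R,5aS,7S,9aS)-7-bromo-2-(bromomethyl)-3,6,6,9a-tetramethyl-2,5,5a,6,7,8,9,9a-octahydro-1-benzoxepine
Conditions: second-generation Grubbs catalyst RuCl2(=CHPh)(H2IMes)(PCy3) (5–10 mol%), toluene, 80 °C
Reagents that add atoms: none
Why: Ring-closing metathesis between the allyl group and the 1,1-disubstituted alkene, both on equatorial arms of the chair cyclohexane, should close the seven-membered ring as the trisubstituted and necessarily cis C3=C4 alkene with loss of ethene.

**Compound list**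

1 | geraniol, (2E)-3,7-dimethylocta-2,6-dien-1-ol | CC(C)=CCC/C(C)=C/CO | starting material
2 | [(2S,3S)-3-methyl-3-(4-methylpent-3-en-1-yl)oxiran-2-yl]methanol | OC[C@@H]1O[C@@]1(C)CCC=C(C)C | intermediate
3 | isopropenylmagnesium bromide (prop-1-en-2-ylmagnesium bromide) | CC(=C)[Mg]Br | starting material
4 | (2R,3S)-3,7-dimethyl-2-(prop-1-en-2-yl)oct-6-ene-1,3-diol | OC[C@@H](C(C)=C)[C@@](C)(O)CCC=C(C)C | intermediate
5 | (2R,3S)-1-(ethenyloxy)-3,7-dimethyl-2-(prop-1-en-2-yl)oct-6-en-3-ol | C=COC[C@@H](C(C)=C)[C@@](C)(O)CCC=C(C)C | intermediate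
6 | (2R,4S,5R)-2-(bromomethyl)-4-methyl-4-(4-methylpent-3-en-1-yl)-5-(prop-1-en-2-yl)-1,3-dioxane | BrC[C@@H]1OC[C@@H](C(C)=C)[C@](C)(CCC=C(C)C)O1 | intermediate
7 | (2R,4S,5R)-2-(bromomethyl)-4-[2-(3,3-dimethyloxiran-2-yl)ethyl]-4-methyl-5-(prop-1-en-2-yl)-1,3-dioxane, both epimers at the oxirane CH | BrC[C@@H]1OC[C@@H](C(C)=C)[C@](C)(CCC2OC2(C)C)O1 | intermediate
8 | 3-[(2R,4S,5R)-2-(bromomethyl)-4-methyl-5-(prop-1-en-2-yl)-1,3-dioxan-4-yl]propanal | BrC[C@@H]1OC[C@@H](C(C)=C)[C@](C)(CCC=O)O1 | intermediate
9 | (2R,4aR,6S,8aS)-2-(bromomethyl)-5,5,8a-trimethylhexahydro-4H-1,3-benzodioxin-6-ol (equatorial hydroxyl) | BrC[C@@H]1OC[C@H]2C(C)(C)[C@@H](O)CC[C@]2(C)O1 | intermediate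
10 | (2R,4aR,8aS)-2-(bromomethyl)-5,5,8a-trimethyl-4a,7,8,8a-tetrahydro-4H-1,3-benzodioxin-6(5H)-one | BrC[C@@H]1OC[C@H]2C(C)(C)C(=O)CC[C@]2(C)O1 | intermediate
11 | (2R,4aR,6R,8aS)-2-(bromomethyl)-5,5,8a-trimethylhexahydro-4H-1,3-benzodioxin-6-ol (axial hydroxyl) | BrC[C@@H]1OC[C@H]2C(C)(C)[C@H](O)CC[C@]2(C)O1 | intermediate
12 | (2R,4aR,6S,8aS)-6-bromo-2-(bromomethyl)-5,5,8a-trimethylhexahydro-4H-1,3-benzodioxine (equatorial bromine) | BrC[C@@H]1OC[C@H]2C(C)(C)[C@@H](Br)CC[C@]2(C)O1 | intermediate
13 | [(1R,3S,6S)-3-bromo-6-{[(2R)-1-bromo-3-methylbut-3-en-2-yl]oxy}-2,2,6-trimethylcyclohexyl]methanol | OC[C@H]1C(C)(C)[C@@H](Br)CC[C@]1(C)O[C@@H](CBr)C(C)=C | intermediate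
14 | (1S,2S,4S)-4-bromo-1-{[(2R)-1-bromo-3-methylbut-3-en-2-yl]oxy}-2-(iodomethyl)-1,3,3-trimethylcyclohexane | IC[C@H]1C(C)(C)[C@@H](Br)CC[C@]1(C)O[C@@H](CBr)C(C)=C | intermediate
15 | vinyl bromide (bromoethene) | C=CBr | starting material
16 | {[(1S,3S,6S)-3-bromo-6-{[(2R)-1-bromo-3-methylbut-3-en-2-yl]oxy}-2,2,6-trimethylcyclohexyl]methyl}zinc iodide | I[Zn]C[C@H]1C(C)(C)[C@@H](Br)CC[C@]1(C)O[C@@H](CBr)C(C)=C | intermediate
17 | (1S,2S,4S)-4-bromo-1-{[(2R)-1-bromo-3-methylbut-3-en-2-yl]oxy}-1,3,3-trimethyl-2-(prop-2-en-1-yl)cyclohexane | C=CC[C@H]1C(C)(C)[C@@H](Br)CC[C@]1(C)O[C@@H](CBr)C(C)=C | intermediate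
18 | palisadin B, (2R,5aS,7S,9aS)-7-bromo-2-(bromomethyl)-3,6,6,9a-tetramethyl-2,5,5a,6,7,8,9,9a-octahydro-1-benzoxepine | CC1=CC[C@H]2C(C)(C)[C@@H](Br)CC[C@]2(C)O[C@H]1CBr | target

**Totals and risks**

Total step count: 12. Longest linear sequence: 12 steps, from geraniol 1.

The three steps most likely to fail:

Step 8. At this neopentyl-type axial carbinol the activated oxygen may leave by anti-elimination towards C7, or with a 1,2-methyl shift from C5, faster than bromide can enter. The fallback sets out from ketone 10 and comes back at 12, so that steps 7 and 8 are both left out. The triphenyl phosphite–bromine adduct with Et3N in CH2Cl2 should convert the ketone, which can enolize only towards C7, into the vinyl bromide (2R,4aR,8aS)-6-bromo-2-(bromomethyl)-5,5,8a-trimethyl-4a,5,8,8a-tetrahydro-4H-1,3-benzodioxine F1. Radical hydrogenation by hydrogen-atom transfer (Mn(dpm)3, PhSiH3, t-BuOOH, i-PrOH) should then add the first hydrogen at C7 and deliver the second to the α-bromo radical at C6 from the open axial side, which leaves bromine equatorial as in 12.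

Step 9. The electron-withdrawing bromomethyl group may make ionization of the acetal so slow that the organocopper reagent decomposes first, or a free oxocarbenium ion may form and lose facial control or shed the tertiary alkyl group. The fallback sets out from 12 and comes back at 13. TiCl4 with bis(trimethylsilyl)acetylene in CH2Cl2 at −78 °C, a stronger activation paired with a silicon nucleophile that substitutes acetals with the same inversion, should give the silylalkyne [(1R,3S,6S)-3-bromo-6-{[(2R)-1-bromo-4-(trimethylsilyl)but-3-yn-2-yl]oxy}-2,2,6-trimethylcyclohexyl]methanol F2. K2CO3 in MeOH should remove the silyl group to give the terminal alkyne [(1R,3S,6S)-3-bromo-6-{[(2R)-1-bromobut-3-yn-2-yl]oxy}-2,2,6-trimethylcyclohexyl]methanol F3. Zirconium-catalysed methylalumination (AlMe3, Cp2ZrCl2, CH2Cl2) followed by protonolysis should add methyl to the inner alkyne carbon and hydrogen to the outer one, which gives the prop-1-en-2-yl group of 13.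

Step 5. The cyclized alkoxy radical may reopen and the tertiary radical may be reduced to an isopropyl group, or the aldehyde may be hydrosilylated, before the ring closure is made permanent. The fallback sets out from 8 and comes back at 10, so that step 6 is left out. Aqueous NH3 and I2 in THF should convert the aldehyde into the nitrile 3-[(2R,4S,5R)-2-(bromomethyl)-4-methyl-5-(prop-1-en-2-yl)-1,3-dioxan-4-yl]propanenitrile F4, which is inert to the silane. Under the same iron hydride conditions the tertiary radical should add to the nitrile carbon in a 6-exo-dig closure that does not reverse. The resulting ketimine (2R,4aR,8aS)-2-(bromomethyl)-5,5,8a-trimethylhexahydro-4H-1,3-benzodioxin-6-imine F5 should hydrolyse to ketone 10 on work-up with dilute acid.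

**Further compounds**

F1 | step 8 | (2R,4aR,8aS)-6-bromo-2-(bromomethyl)-5,5,8a-trimethyl-4a,5,8,8a-tetrahydro-4H-1,3-benzodioxine | BrC[C@@H]1OC[C@H]2C(C)(C)C(Br)=CC[C@]2(C)O1
F2 | step 9 | [(1R,3S,6S)-3-bromo-6-{[(2R)-1-bromo-4-(trimethylsilyl)but-3-yn-2-yl]oxy}-2,2,6-trimethylcyclohexyl]methanol | OC[C@H]1C(C)(C)[C@@H](Br)CC[C@]1(C)O[C@@H](CBr)C#C[Si](C)(C)C
F3 | step 9 | [(1R,3S,6S)-3-bromo-6-{[(2R)-1-bromobut-3-yn-2-yl]oxy}-2,2,6-trimethylcyclohexyl]methanol | OC[C@H]1C(C)(C)[C@@H](Br)CC[C@]1(C)O[C@@H](CBr)C#C
F4 | step 5 | 3-[(2R,4S,5R)-2-(bromomethyl)-4-methyl-5-(prop-1-en-2-yl)-1,3-dioxan-4-yl]propanenitrile | BrC[C@@H]1OC[C@@H](C(C)=C)[C@](C)(CCC#N)O1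
F5 | step 5 | (2R,4aR,8aS)-2-(bromomethyl)-5,5,8a-trimethylhexahydro-4H-1,3-benzodioxin-6-imine | BrC[C@@H]1OC[C@H]2C(C)(C)C(=N)CC[C@]2(C)O1
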